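**Plan**

1. Numbering used below: cyclopentane C1 (ring-fusion CH), C2, C3 (CHOH), C4 (CMe2), C5 (ring-fusion C–OH); seven-membered ring C5–C6–C7–C8 (CHMe)–C9 (Me, side chain)–C10 (C=O)–C1; side chain C11–C12 to the butenolide.
2. Retrosynthetic cuts, in order: butenolide back to a 3-furyl group; C1 epimer; C8–C9 by retro-Claisen (C6=C7 added, oxygen tied from C10 to C6 as a temporary tetrahydrofuran); C9–C11 (B-alkyl Suzuki–Miyaura) and O–C10 (iodoetherification); C1–C10 (alkynyl opening of an epoxide); C5–C6 (carbonylative coupling).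
3. Enabling feature: ring ketone C10 with its α-quaternary C9 and neighbouring C8 becomes a γ,δ-unsaturated ketone once a C6=C7 alkene is written in. Because C6 and C10 hang on the adjacent ring-fusion atoms C5 and C1, the allyl vinyl ether can be held in a five-membered ether ring (O, C10, C1, C5, C6), so the Claisen rearrangement is a ring expansion.
4. Forward order: cyclopentane (from 2,2-dimethylcyclopentane-1,3-dione), then the temporary tetrahydrofuran, then the seven-membered ring by [3,3] ring expansion as the last ring built; the furan is carried intact and only oxidised to the butenolide at the end.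
5. Stereochemistry: C3 from CBS desymmetrisation; C5 from hydroxyl-directed epoxidation and C1 (provisionally) from anti epoxide opening; C6 from chelation-controlled reduction, then relayed by the [3,3] shift to C8 and quaternary C9 through the (E)-propenyl and (E)-enol ether geometries; C1 finally by equilibration to the trans-fused ketol.

Key step: step 13

Assumption: both CBS reductions follow the usual large/small-substituent model (quaternary or α-branched carbon as the large group); should either carbinol form with the opposite sense, the enantiomeric catalyst would be used.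

**Route**

Step 1
Reactants: 1 2,2-dimethylcyclopentane-1,3-dione
Product: 2 (R)-3-hydroxy-2,2-dimethylcyclopentan-1-one
Conditions: (S)-2-methyl-CBS-oxazaborolidine (C18H20BNO, 20 mol %), catecholborane (1.1 equiv), toluene, −78 → −40 °C; aq. NaOH work-up
Reagents that add atoms: none
Why: Corey–Bakshi–Shibata reduction desymmetrises the achiral diketone, and with C(CH3)2 as the large and CH2 as the small substituent the (S)-catalyst should give the (R)-carbinol (C3), low temperature and one equivalent of borane limiting over-reduction.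

Step 2
Reactants: 2 (R)-3-hydroxy-2,2-dimethylcyclopentan-1-one
Product: 3 (R)-3-[(tert-butyldimethylsilyl)oxy]-2,2-dimethylcyclopentan-1-one
Conditions: TBSCl, imidazole, DMF, rt
Reagents that add atoms: tert-butyldimethylsilyl chloride, CC(C)(C)[Si](C)(C)Cl
Why: Standard silylation of a secondary alcohol gives an ether that should survive every later step up to the final fluoride cleavage.

Step 3
Reactants: 3 (R)-3-[(tert-butyldimethylsilyl)oxy]-2,2-dimethylcyclopentan-1-one
Product: 4 (R)-4-[(tert-butyldimethylsilyl)oxy]-5,5-dimethylcyclopent-1-en-1-yl trifluoromethanesulfonate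
Conditions: LiN(SiMe3)2, THF, −78 °C; then PhNTf2, −78 → 0 °C
Reagents that add atoms: N-phenylbis(trifluoromethanesulfonimide), O=S(=O)(N(c1ccccc1)S(=O)(=O)C(F)(F)F)C(F)(F)F
Why: Only C1 carries α-hydrogens (C4 is quaternary), so enolate formation and O-triflation should give a single enol triflate.

Step 4
Reactants: 4 (R)-4-[(tert-butyldimethylsilyl)oxy]-5,5-dimethylcyclopent-1-en-1-yl trifluoromethanesulfonate; 5 (E)-prop-1-en-1-ylboronic acid
Product: 6 (E)-1-[(R)-4-[(tert-butyldimethylsilyl)oxy]-5,5-dimethylcyclopent-1-en-1-yl]but-2-en-1-one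
Conditions: CO (1 atm), Pd(dppf)Cl2 (5 mol %), K2CO3, THF, 60 °C
Reagents that add atoms: carbon monoxide, [C-]#[O+]
Why: Carbonylative Suzuki–Miyaura coupling (oxidative addition of the enol triflate to zerovalent palladium, CO insertion, transmetalation, reductive elimination) should give the cross-conjugated dienone with the (E)-propenyl geometry retained and C6 installed as the carbonyl carbon.

Step 5
Reactants: 6 (E)-1-[(R)-4-[(tert-butyldimethylsilyl)oxy]-5,5-dimethylcyclopent-1-en-1-yl]but-2-en-1-one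
Product: 7 (R,E)-1-[(R)-4-[(tert-butyldimethylsilyl)oxy]-5,5-dimethylcyclopent-1-en-1-yl]but-2-en-1-ol
Conditions: (S)-2-methyl-CBS-oxazaborolidine (C18H20BNO, 20 mol %), catecholborane, toluene, −78 °C
Reagents that add atoms: none
Why: CBS 1,2-reduction with the α-branched cyclopentenyl group as the large and the propenyl group as the small substituent should give the (R)-carbinol at C6, which is needed only to steer the next step.

Step 6
Reactants: 7 (R,E)-1-[(R)-4-[(tert-butyldimethylsilyl)oxy]-5,5-dimethylcyclopent-1-en-1-yl]but-2-en-1-ol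
Product: 8 (R,E)-1-[(1R,3R,5R)-3-[(tert-butyldimethylsilyl)oxy]-2,2-dimethyl-6-oxabicyclo[3.1.0]hexan-1-yl]but-2-en-1-ol
Conditions: VO(acac)2 (5 mol %), t-BuOOH (decane solution), CH2Cl2, 0 °C → rt
Reagents that add atoms: tert-butyl hydroperoxide, CC(C)(C)OO
Why: Hydroxyl-directed epoxidation through a vanadium alkylperoxide bound to the C6 alkoxide should take the trisubstituted ring alkene in preference to the propenyl group, and the geminal C4 substituent (A(1,2) strain) makes delivery erythro-selective, which for the (R)-carbinol is the face anti to the C3 silyl ether (C5–O α).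

Step 7
Reactants: 8 (R,E)-1-[(1R,3R,5R)-3-[(tert-butyldimethylsilyl)oxy]-2,2-dimethyl-6-oxabicyclo[3.1.0]hexan-1-yl]but-2-en-1-ol; 9 1-propynyllithium
Product: 11 (R,E)-1-[(1R,3R,5R)-3-[(tert-butyldimethylsilyl)oxy]-1-hydroxy-2,2-dimethyl-5-(prop-1-yn-1-yl)cyclopentyl]but-2-en-1-ol, via diethyl(prop-1-ynyl)aluminium 10 (not isolated)
Conditions: 9, Et2AlCl, toluene, 0 °C; then 8, 0 °C → rt; aq. potassium sodium tartrate work-up
Reagents that add atoms: none
Why: Alkynylalane opening of a 2,3-epoxy alcohol should occur at the distal secondary carbon C1 with inversion, so the propynyl group ends trans to the new tertiary C5–OH and cis to C6, the relationship the later ether ring needs.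

Step 8
Reactants: 11 (R,E)-1-[(1R,3R,5R)-3-[(tert-butyldimethylsilyl)oxy]-1-hydroxy-2,2-dimethyl-5-(prop-1-yn-1-yl)cyclopentyl]but-2-en-1-ol
Product: 12 (E)-1-[(1R,3R,5R)-3-[(tert-butyldimethylsilyl)oxy]-1-hydroxy-2,2-dimethyl-5-(prop-1-yn-1-yl)cyclopentyl]but-2-en-1-one
Conditions: 2-iodoxybenzoic acid (IBX), DMSO, rt
Reagents that add atoms: none
Why: IBX should oxidise the secondary allylic alcohol of the 1,2-diol to the α-hydroxy enone without glycol cleavage, the tertiary alcohol being inert.

Step 9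
Reactants: 12 (E)-1-[(1R,3R,5R)-3-[(tert-butyldimethylsilyl)oxy]-1-hydroxy-2,2-dimethyl-5-(prop-1-yn-1-yl)cyclopentyl]but-2-en-1-one
Product: 13 (S,E)-1-[(1R,3R,5R)-3-[(tert-butyldimethylsilyl)oxy]-1-hydroxy-2,2-dimethyl-5-(prop-1-yn-1-yl)cyclopentyl]but-2-en-1-ol
Conditions: Zn(BH4)2, Et2O, −30 → 0 °C
Reagents that add atoms: none
Why: In this chelation-controlled 1,2-reduction zinc holds the tertiary C5–OH and the C6 carbonyl syn-periplanar, and hydride should enter from the ring-CH (C1) side, which carries only the slim alkynyl group, rather than past the C(CH3)2 group, giving the (S)-carbinol.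

Step 10
Reactants: 13 (S,E)-1-[(1R,3R,5R)-3-[(tert-butyldimethylsilyl)oxy]-1-hydroxy-2,2-dimethyl-5-(prop-1-yn-1-yl)cyclopentyl]but-2-en-1-ol
Product: 14 (1E,3S,3aR,5R,6aS)-5-[(tert-butyldimethylsilyl)oxy]-1-(1-iodoethylidene)-4,4-dimethyl-3-[(E)-prop-1-en-1-yl]hexahydro-1H-cyclopenta[c]furan-3a-ol
Conditions: N-iodosuccinimide, NaHCO3, CH2Cl2, −20 → 0 °C, dark
Reagents that add atoms: N-iodosuccinimide, O=C1CCC(=O)N1I
Why: Electrophilic 5-exo-dig iodoetherification with anti attack by the C6 hydroxyl, the only one that can reach C10 (the C5 hydroxyl is trans to the alkynyl group), should close the cis-fused tetrahydrofuran and place iodine trans to the ring oxygen, fixing the enol ether geometry (methyl syn to O).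

Step 11
Reactants: 15 furan-3-carbaldehyde
Product: 16 3-vinylfuran
Conditions: Ph3PCH3Br, KOtBu, Et2O, 0 °C → rt; product used as a titrated solution
Reagents that add atoms: methyltriphenylphosphonium bromide, C[P+](c1ccccc1)(c1ccccc1)c1ccccc1.[Br-]
Why: Wittig methylenation of an unhindered aromatic aldehyde is routine.

Step 12
Reactants: 14 (1E,3S,3aR,5R,6aS)-5-[(tert-butyldimethylsilyl)oxy]-1-(1-iodoethylidene)-4,4-dimethyl-3-[(E)-prop-1-en-1-yl]hexahydro-1H-cyclopenta[c]furan-3a-ol; 16 3-vinylfuran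
Product: 18 (1E,3S,3aR,5R,6aS)-5-[(tert-butyldimethylsilyl)oxy]-1-[4-(furan-3-yl)butan-2-ylidene]-4,4-dimethyl-3-[(E)-prop-1-en-1-yl]hexahydro-1H-cyclopenta[c]furan-3a-ol, via B-[2-(furan-3-yl)ethyl]-9-borabicyclo[3.3.1]nonane 17 (not isolated)
Conditions: 16, 9-BBN dimer, THF, 0 °C → rt; then 14, Pd(dppf)Cl2 (10 mol %), AsPh3, Cs2CO3, DMF/H2O, rt → 45 °C
Reagents that add atoms: none
Why: B-alkyl Suzuki–Miyaura coupling (anti-Markovnikov hydroboration, then zerovalent-palladium coupling with retention at the alkenyl iodide) should place the furylethyl chain trans to the ring oxygen, giving the (E)-tetrasubstituted enol ether.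

Step 13
Reactants: 18 (1E,3S,3aR,5R,6aS)-5-[(tert-butyldimethylsilyl)oxy]-1-[4-(furan-3-yl)butan-2-ylidene]-4,4-dimethyl-3-[(E)-prop-1-en-1-yl]hexahydro-1H-cyclopenta[c]furan-3a-ol
Product: 19 (2R,3aS,5S,6R,8aR)-2-[(tert-butyldimethylsilyl)oxy]-5-[2-(furan-3-yl)ethyl]-8a-hydroxy-1,1,5,6-tetramethyl-2,3,3a,5,6,8a-hexahydroazulen-4(1H)-one
Conditions: o-xylene (degassed), i-Pr2NEt (0.2 equiv), 2,6-di-tert-butyl-4-methylphenol (trace), sealed tube, 180 °C
Reagents that add atoms: none
Why: Thermal [3,3]-sigmatropic (Claisen) rearrangement of the allyl vinyl ether C9=C10–O–C6–C7=C8 held inside the 2-alkylidene-5-alkenyltetrahydrofuran: C6–O breaks as C8–C9 forms and the carbonyl appears at C10. The closest known reaction type is the Claisen ring expansion of 2-methylene-5-vinyltetrahydrofurans to cyclohept-4-enones. The seven-membered ring (C10, C9, C8, C7, C6, C5, C1) is closed by ring expansion, the five-membered ether ring being traded for the carbocycle through a single chair-like six-atom array in which the C5–C1 tether forces C5 onto the inside position of the allyl unit, hence the cis C6=C7 alkene and a cis ring fusion. Quaternary C9 is controlled by the (E)-enol ether geometry (methyl syn to the ring oxygen) and by the face of attack, which is the ether-ring face bearing the propenyl group (convex face, syn to C5–OH), that is by the C6 configuration; C8 is controlled by the (E)-propenyl geometry, its methyl group pseudo-equatorial, so the C6 carbinol chirality is relayed to both centres. The selectivity required is facial and geometrical (there is no regiochemical alternative and the tether cannot span a boat array), and it is secured by the bicyclic constraint and by base-buffered, acid-free conditions that keep both alkene geometries intact.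

Step 14
Reactants: 19 (2R,3aS,5S,6R,8aR)-2-[(tert-butyldimethylsilyl)oxy]-5-[2-(furan-3-yl)ethyl]-8a-hydroxy-1,1,5,6-tetramethyl-2,3,3a,5,6,8a-hexahydroazulen-4(1H)-one
Product: 20 (2R,3aS,5S,6R,8aR)-2-[(tert-butyldimethylsilyl)oxy]-5-[2-(furan-3-yl)ethyl]-8a-hydroxy-1,1,5,6-tetramethyloctahydroazulen-4(1H)-one
Conditions: 2-nitrobenzenesulfonylhydrazide (excess), Et3N, CH2Cl2, rt
Reagents that add atoms: none
Why: Diimide transfers H2 to the cis-disubstituted ring alkene in a concerted syn fashion without metal hydride intermediates, so no double-bond migration can scramble C8 and the furan and ketone should be untouched.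

Step 15
Reactants: 20 (2R,3aS,5S,6R,8aR)-2-[(tert-butyldimethylsilyl)oxy]-5-[2-(furan-3-yl)ethyl]-8a-hydroxy-1,1,5,6-tetramethyloctahydroazulen-4(1H)-one
Product: 21 (2R,3aR,5S,6R,8aR)-2-[(tert-butyldimethylsilyl)oxy]-5-[2-(furan-3-yl)ethyl]-8a-hydroxy-1,1,5,6-tetramethyloctahydroazulen-4(1H)-one
Conditions: DBU, toluene, 60 °C
Reagents that add atoms: none
Why: Base-mediated enolisation and reprotonation at C1, the only enolisable position (C9 is quaternary), should favour the trans-fused isomer, in which the C5 hydroxyl and the C10 carbonyl are cis on the cyclopentane and can form an intramolecular hydrogen bond.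

Step 16
Reactants: 21 (2R,3aR,5S,6R,8aR)-2-[(tert-butyldimethylsilyl)oxy]-5-[2-(furan-3-yl)ethyl]-8a-hydroxy-1,1,5,6-tetramethyloctahydroazulen-4(1H)-one
Product: 23 4-{2-[(2R,3aR,5S,6R,8aR)-2-[(tert-butyldimethylsilyl)oxy]-8a-hydroxy-1,1,5,6-tetramethyl-4-oxodecahydroazulen-5-yl]ethyl}furan-2(5H)-one, via 5-hydroxybutenolide 22 (not isolated)
Conditions: O2, visible light, 5,10,15,20-tetraphenylporphyrin (cat.), i-Pr2NEt, CH2Cl2, −78 °C; then NaBH4, EtOH, 0 °C; then 1 M HCl
Reagents that add atoms: dioxygen, O=O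
Why: [4+2] photooxygenation of the 3-alkylfuran and hindered-amine-induced Kornblum–DeLaMare collapse at the less hindered C–H give the 4-alkyl-5-hydroxybutenolide, whose masked aldehyde is reduced by borohydride and relactonised on acidification, while the C10 ketone, flanked by two fully substituted carbons, should survive brief cold borohydride.

Step 17
Reactants: 23 4-{2-[(2R,3aR,5S,6R,8aR)-2-[(tert-butyldimethylsilyl)oxy]-8a-hydroxy-1,1,5,6-tetramethyl-4-oxodecahydroazulen-5-yl]ethyl}furan-2(5H)-one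
Product: 24 4-{2-[(2R,3aR,5S,6R,8aR)-2,8a-dihydroxy-1,1,5,6-tetramethyl-4-oxodecahydroazulen-5-yl]ethyl}furan-2(5H)-one
Conditions: aq. HF (48 %), MeCN, rt
Reagents that add atoms: none
Why: Acidic fluoride cleaves the hindered secondary silyl ether while avoiding the basic conditions that could trigger retro-aldol of the ketol or isomerisation of the butenolide.

**Compound list**

1 | 2,2-dimethylcyclopentane-1,3-dione | CC1(C)C(=O)CCC1=O | starting material
2 | (R)-3-hydroxy-2,2-dimethylcyclopentan-1-one | O=C1CC[C@@H](O)C1(C)C | intermediate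
3 | (R)-3-[(tert-butyldimethylsilyl)oxy]-2,2-dimethylcyclopentan-1-one | O=C1CC[C@@H](O[Si](C)(C)C(C)(C)C)C1(C)C | intermediate
4 | (R)-4-[(tert-butyldimethylsilyl)oxy]-5,5-dimethylcyclopent-1-en-1-yl trifluoromethanesulfonate | O=S(=O)(OC1=CC[C@@H](O[Si](C)(C)C(C)(C)C)C1(C)C)C(F)(F)F | intermediate
5 | (E)-prop-1-en-1-ylboronic acid | C/C=C/B(O)O | starting material
6 | (E)-1-[(R)-4-[(tert-butyldimethylsilyl)oxy]-5,5-dimethylcyclopent-1-en-1-yl]but-2-en-1-one | C/C=C/C(=O)C1=CC[C@@H](O[Si](C)(C)C(C)(C)C)C1(C)C | intermediate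
7 | (R,E)-1-[(R)-4-[(tert-butyldimethylsilyl)oxy]-5,5-dimethylcyclopent-1-en-1-yl]but-2-en-1-ol | C/C=C/[C@@H](O)C1=CC[C@@H](O[Si](C)(C)C(C)(C)C)C1(C)C | intermediate
8 | (R,E)-1-[(1R,3R,5R)-3-[(tert-butyldimethylsilyl)oxy]-2,2-dimethyl-6-oxabicyclo[3.1.0]hexan-1-yl]but-2-en-1-ol | C/C=C/[C@@H](O)[C@@]12O[C@@H]1C[C@@H](O[Si](C)(C)C(C)(C)C)C2(C)C | intermediate
9 | 1-propynyllithium | [Li]C#CC | starting material
10 | diethyl(prop-1-ynyl)aluminium | CC[Al](CC)C#CC | intermediate
11 | (R,E)-1-[(1R,3R,5R)-3-[(tert-butyldimethylsilyl)oxy]-1-hydroxy-2,2-dimethyl-5-(prop-1-yn-1-yl)cyclopentyl]but-2-en-1-ol | C/C=C/[C@@H](O)[C@@]1(O)[C@@H](C#CC)C[C@@H](O[Si](C)(C)C(C)(C)C)C1(C)C | intermediate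
12 | (E)-1-[(1R,3R,5R)-3-[(tert-butyldimethylsilyl)oxy]-1-hydroxy-2,2-dimethyl-5-(prop-1-yn-1-yl)cyclopentyl]but-2-en-1-one | C/C=C/C(=O)[C@@]1(O)[C@@H](C#CC)C[C@@H](O[Si](C)(C)C(C)(C)C)C1(C)C | intermediate
13 | (S,E)-1-[(1R,3R,5R)-3-[(tert-butyldimethylsilyl)oxy]-1-hydroxy-2,2-dimethyl-5-(prop-1-yn-1-yl)cyclopentyl]but-2-en-1-ol | C/C=C/[C@H](O)[C@@]1(O)[C@@H](C#CC)C[C@@H](O[Si](C)(C)C(C)(C)C)C1(C)C | intermediate
14 | (1E,3S,3aR,5R,6aS)-5-[(tert-butyldimethylsilyl)oxy]-1-(1-iodoethylidene)-4,4-dimethyl-3-[(E)-prop-1-en-1-yl]hexahydro-1H-cyclopenta[c]furan-3a-ol | C/C=C/[C@@H]1O/C(=C(\C)I)[C@H]2C[C@@H](O[Si](C)(C)C(C)(C)C)C(C)(C)[C@@]12O | intermediate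
15 | furan-3-carbaldehyde | O=Cc1ccoc1 | starting material
16 | 3-vinylfuran | C=Cc1ccoc1 | intermediate
17 | B-[2-(furan-3-yl)ethyl]-9-borabicyclo[3.3.1]nonane | B1(CCc2ccoc2)C2CCCC1CCC2 | intermediate
18 | (1E,3S,3aR,5R,6aS)-5-[(tert-butyldimethylsilyl)oxy]-1-[4-(furan-3-yl)butan-2-ylidene]-4,4-dimethyl-3-[(E)-prop-1-en-1-yl]hexahydro-1H-cyclopenta[c]furan-3a-ol | C/C=C/[C@@H]1O/C(=C(\C)CCc3ccoc3)[C@H]2C[C@@H](O[Si](C)(C)C(C)(C)C)C(C)(C)[C@@]12O | intermediate
19 | (2R,3aS,5S,6R,8aR)-2-[(tert-butyldimethylsilyl)oxy]-5-[2-(furan-3-yl)ethyl]-8a-hydroxy-1,1,5,6-tetramethyl-2,3,3a,5,6,8a-hexahydroazulen-4(1H)-one | C[C@@H]1C=C[C@@]2(O)[C@H](C[C@@H](O[Si](C)(C)C(C)(C)C)C2(C)C)C(=O)[C@@]1(C)CCc1ccoc1 | intermediate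
20 | (2R,3aS,5S,6R,8aR)-2-[(tert-butyldimethylsilyl)oxy]-5-[2-(furan-3-yl)ethyl]-8a-hydroxy-1,1,5,6-tetramethyloctahydroazulen-4(1H)-one | C[C@@H]1CC[C@@]2(O)[C@H](C[C@@H](O[Si](C)(C)C(C)(C)C)C2(C)C)C(=O)[C@@]1(C)CCc1ccoc1 | intermediate
21 | (2R,3aR,5S,6R,8aR)-2-[(tert-butyldimethylsilyl)oxy]-5-[2-(furan-3-yl)ethyl]-8a-hydroxy-1,1,5,6-tetramethyloctahydroazulen-4(1H)-one | C[C@@H]1CC[C@@]2(O)[C@@H](C[C@@H](O[Si](C)(C)C(C)(C)C)C2(C)C)C(=O)[C@@]1(C)CCc1ccoc1 | intermediate
22 | 4-{2-[(2R,3aR,5S,6R,8aR)-2-[(tert-butyldimethylsilyl)oxy]-8a-hydroxy-1,1,5,6-tetramethyl-4-oxodecahydroazulen-5-yl]ethyl}-5-hydroxyfuran-2(5H)-one (lactol epimers) | C[C@@H]1CC[C@@]2(O)[C@@H](C[C@@H](O[Si](C)(C)C(C)(C)C)C2(C)C)C(=O)[C@@]1(C)CCC1=CC(=O)OC1O | intermediate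
23 | 4-{2-[(2R,3aR,5S,6R,8aR)-2-[(tert-butyldimethylsilyl)oxy]-8a-hydroxy-1,1,5,6-tetramethyl-4-oxodecahydroazulen-5-yl]ethyl}furan-2(5H)-one | C[C@@H]1CC[C@@]2(O)[C@@H](C[C@@H](O[Si](C)(C)C(C)(C)C)C2(C)C)C(=O)[C@@]1(C)CCC1=CC(=O)OC1 | intermediate
24 | 4-{2-[(2R,3aR,5S,6R,8aR)-2,8a-dihydroxy-1,1,5,6-tetramethyl-4-oxodecahydroazulen-5-yl]ethyl}furan-2(5H)-one | C[C@@H]1CC[C@@]2(O)[C@@H](C[C@@H](O)C2(C)C)C(=O)[C@@]1(C)CCC1=CC(=O)OC1 | target

**Totals and risks**

Total step count: 17. Longest linear sequence: 16 (steps 1–10 and 12–17; step 11 is the side branch).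

Three steps most likely to fail:

1. Step 13. The rearrangement may stall, or divert to ionisation and elimination, at the temperature needed, because a quaternary carbon is formed next to a tertiary one in a constrained bicyclic transition state. Fallback: setting out from 18, the thermal concerted process is replaced by a Lewis-acid-driven ring expansion with in situ reduction. Treatment with Al(i-Bu)3 in CH2Cl2 (−78 °C → rt) coordinates the ring oxygen, polarises the C6–O bond and lets the aluminium enolate and the allyl terminus recombine at C8 at low temperature. The ketone so formed is reduced at once by β-hydride transfer from the reagent to the cycloheptenol, the C10 carbinol of 19, F1. Oxidation of this secondary alcohol with IBX in DMSO then gives the ketone, and the route is rejoined at 19.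

2. Step 15. The β-hydroxy ketone may open by retro-aldol fragmentation under base, or the equilibrium may not lie on the trans-fused side. Fallback: setting out from 20, C1 is set under kinetic rather than thermodynamic control. The tertiary hydroxyl is silylated with N-(trimethylsilyl)imidazole to give the C5 trimethylsilyl ether of 20, F2. Deprotonation with KN(SiMe3)2 in THF at −78 °C gives the potassium enolate of F2, F3. A cold quench with acetic acid should protonate C1 on the face anti to the bulky C5 silyloxy group and give the trans-fused C5 trimethylsilyl ether, F4. Mild methanolysis (PPTS, MeOH, 0 °C) removes the tertiary trimethylsilyl group without base and returns to the route at 21.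

3. Step 10. Iodonium formation at the propenyl alkene with capture by the tertiary C5 hydroxyl (5-endo closure), or 6-endo attack on the alkyne, may compete with the wanted 5-exo-dig closure. Fallback: setting out from 13, the enol ether is assembled without electrophilic iodine. Furan-3-carbaldehyde 15 is converted by Takai olefination (CrCl2, CHBr3, THF) into (E)-3-(2-bromovinyl)furan, F5. The dilithium alkoxide of 13 (n-BuLi) is cyclised under zerovalent-palladium catalysis (Pd(OAc)2, PPh3, THF, 60 °C) in the presence of F5: anti-oxypalladation of the alkyne by the alkenylpalladium bromide and reductive elimination should give the dienyl ether analogue of 18, F6, with the same enol ether geometry. Claisen ring expansion under the conditions of step 13 gives the C11=C12 unsaturated analogue of 19, F7. Excess diimide then saturates both disubstituted alkenes and the route is rejoined at 20, steps 12 and 14 being bypassed as well.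

**Further compounds**

F1 | step 13 | 2-[(tert-butyldimethylsilyl)oxy]-5-[2-(furan-3-yl)ethyl]-1,1,5,6-tetramethyl-1,2,3,3a,4,5,6,8a-octahydroazulene-4,8a-diol (ring stereocentres as in 19; C4 carbinol as formed) | C[C@@H]1C=C[C@@]2(O)[C@H](C[C@@H](O[Si](C)(C)C(C)(C)C)C2(C)C)C(O)[C@@]1(C)CCc1ccoc1
F2 | step 15 | C5 (position 8a) trimethylsilyl ether of 20 (cis-fused) | C[C@@H]1CC[C@@]2(O[Si](C)(C)C)[C@H](C[C@@H](O[Si](C)(C)C(C)(C)C)C2(C)C)C(=O)[C@@]1(C)CCc1ccoc1
F3 | step 15 | potassium C1=C10 enolate of F2 | C[C@@H]1CC[C@@]2(O[Si](C)(C)C)C(C[C@@H](O[Si](C)(C)C(C)(C)C)C2(C)C)=C([O-])[C@@]1(C)CCc1ccoc1.[K+]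
F4 | step 15 | C5 (position 8a) trimethylsilyl ether of 21 (trans-fused) | C[C@@H]1CC[C@@]2(O[Si](C)(C)C)[C@@H](C[C@@H](O[Si](C)(C)C(C)(C)C)C2(C)C)C(=O)[C@@]1(C)CCc1ccoc1
F5 | step 10 | (E)-3-(2-bromovinyl)furan | Br/C=C/c1ccoc1
F6 | step 10 | (1E,3S,3aR,5R,6aS)-5-[(tert-butyldimethylsilyl)oxy]-1-[(E)-4-(furan-3-yl)but-3-en-2-ylidene]-4,4-dimethyl-3-[(E)-prop-1-en-1-yl]hexahydro-1H-cyclopenta[c]furan-3a-ol | C/C=C/[C@@H]1O/C(=C(\C)/C=C/c3ccoc3)[C@H]2C[C@@H](O[Si](C)(C)C(C)(C)C)C(C)(C)[C@@]12O
F7 | step 10 | 2-[(tert-butyldimethylsilyl)oxy]-5-[(E)-2-(furan-3-yl)vinyl]-8a-hydroxy-1,1,5,6-tetramethyl-2,3,3a,5,6,8a-hexahydroazulen-4(1H)-one (ring stereocentres as in 19) | C[C@@H]1C=C[C@@]2(O)[C@H](C[C@@H](O[Si](C)(C)C(C)(C)C)C2(C)C)C(=O)[C@@]1(C)/C=C/c1ccoc1
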